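**Assumption and shorthand (one line):** the stereocentre in the SMILES is (R) at C2 of the chromene; commercial (R)-(−)-linalool of high ee (≥97 %) is used and fixes the ee of the target; SEM = CH2OCH2CH2SiMe3, so "SEM-oxy" = OCH2OCH2CH2SiMe3.

## Retrosynthetic overview

1. Target ⇐ fluoride removal of three SEM groups from the protected dihydrochalcone.
2. Key disconnection: the aryl–CH2 bond of ArCO–CH2–CH2–Ar'. The ketone β-carbon acts as nucleophile (palladium homoenolate from a 1-arylcyclopropanol) and is joined to the C5 bromide of the chromene.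
3. Cyclopropanol ⇐ Kulinkovich reaction on SEM-protected methyl 2,4-dihydroxybenzoate (ring A is bought).
4. Bromochromene ⇐ ring-closing metathesis of a styrenyl tertiary allyl aryl ether ⇐ SNAr of (R)-linalool alkoxide on a 2-fluorobenzaldehyde (ring B is bought). The C–O bond at the stereocentre is never broken. The side-chain (E)-allylic alcohol comes from hydroxyselenation–elimination.
5. Ring order: both benzene rings are bought; the 2H-pyran ring is the only target ring built (step 6); a transient cyclopropane is made in step 8 and opened in step 9.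

## Route

**Step 1**
Reactants: 1 4-bromo-2-fluorophenol
Product: 2 4-bromo-2-fluoro-1-(SEM-oxy)benzene
Conditions: SEMCl, K2CO3, DMF, 0 °C→rt
Reagents that add atoms: 2-(trimethylsilyl)ethoxymethyl chloride (SEMCl), C[Si](C)(C)CCOCCl
Why: Williamson-type O-alkylation (SN2 on the α-chloro ether) gives an SEM acetal that survives the amide base, alkoxide, ylide, peroxide, palladium and ruthenium steps ahead and is removed at the end with fluoride, without acid.

**Step 2**
Reactants: 2 4-bromo-2-fluoro-1-(SEM-oxy)benzene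
Product: 4 6-bromo-2-fluoro-3-(SEM-oxy)benzaldehyde, via aryllithium 3 (not isolated)
Conditions: LiN(iPr)2, THF, −78 °C; DMF, −78→0 °C; H2O
Reagents that add atoms: N,N-dimethylformamide (DMF), CN(C)C=O
Why: Directed ortho-metalation/formylation: the amide base removes the most acidic ring hydrogen, the one between F and Br (the thermodynamic site, so no halogen dance; the hydrogen next to OSEM would need an alkyllithium), and at −78 °C aryllithium 3 is trapped by DMF before it can lose LiF or LiBr to an aryne.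

**Step 3**
Reactants: 4 6-bromo-2-fluoro-3-(SEM-oxy)benzaldehyde; 5 (R)-(−)-linalool
Product: 7 6-bromo-2-{[(3R)-3,7-dimethylocta-1,6-dien-3-yl]oxy}-3-(SEM-oxy)benzaldehyde, via potassium linaloolate 6 (not isolated)
Conditions: KN(SiMe3)2 on 5, THF, 0 °C; then 4, THF/DMF, 0 °C→rt
Reagents that add atoms: none
Why: Nucleophilic aromatic substitution (SNAr, addition–elimination): the tertiary alkoxide 6, which has no α-hydrogen and so cannot reduce the aldehyde, displaces the fluoride ortho to the formyl group (fluoride reacts far faster than the bromide at the other ortho position), and since only the O–H bond of linalool is broken its (R) centre is carried unchanged into 7 as the future C2 of the chromene.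

**Step 4**
Reactants: 7 6-bromo-2-{[(3R)-3,7-dimethylocta-1,6-dien-3-yl]oxy}-3-(SEM-oxy)benzaldehyde
Product: 8 1-bromo-3-{[(3R)-3,7-dimethylocta-1,6-dien-3-yl]oxy}-2-ethenyl-4-(SEM-oxy)benzene
Conditions: Ph3PCH3Br, KOtBu, THF, 0 °C→rt
Reagents that add atoms: methyltriphenylphosphonium bromide, C[P+](c1ccccc1)(c1ccccc1)c1ccccc1.[Br-]
Why: Wittig methylenation of the non-enolisable aldehyde installs the styrene needed for ring closure under basic conditions that leave the aryl bromide, the SEM acetal and the tertiary allyl aryl ether untouched.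

**Step 5**
Reactants: 8 1-bromo-3-{[(3R)-3,7-dimethylocta-1,6-dien-3-yl]oxy}-2-ethenyl-4-(SEM-oxy)benzene
Product: 11 (3E,6R)-6-[3-bromo-2-ethenyl-6-(SEM-oxy)phenoxy]-2,6-dimethylocta-3,7-dien-2-ol, via hydroxy selenide 9 (not isolated), via selenoxide 10 (not isolated)
Conditions: PhSeSePh, 30% aq H2O2, MgSO4, CH2Cl2, 0 °C→rt; then t-BuOOH, rt
Reagents that add atoms: benzeneselenenic acid PhSeOH, O[Se]c1ccccc1 (made in the flask from diphenyl diselenide, c1ccc(cc1)[Se][Se]c1ccccc1, and hydrogen peroxide, OO; it supplies the OH oxygen)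
Why: Hydroxyselenation–selenoxide elimination (Sharpless allylic-alcohol synthesis): PhSeOH adds in the Markovnikov sense only to the electron-rich trisubstituted alkene (OH on the tertiary carbon, SePh on the secondary carbon, 9), and after oxidation the selenoxide 10 can only take a syn hydrogen from the neighbouring CH2, which gives the transposed (E)-allylic tertiary alcohol; with the linalool oxygen already arylated no cyclic ether can form and the quaternary centre is not involved.

**Step 6**
Reactants: 11 (3E,6R)-6-[3-bromo-2-ethenyl-6-(SEM-oxy)phenoxy]-2,6-dimethylocta-3,7-dien-2-ol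
Product: 12 (3E)-5-[(2R)-5-bromo-2-methyl-8-(SEM-oxy)-2H-chromen-2-yl]-2-methylpent-3-en-2-ol
Conditions: second-generation Grubbs catalyst RuCl2(=CHPh)(SIMes)(PCy3) (5 mol%), CH2Cl2, 40 °C, dark
Reagents that add atoms: none
Why: Ring-closing olefin metathesis between the styrene and the vinyl group on the quaternary carbon closes the six-membered 2H-pyran ring with loss of ethylene (closure onto the hindered internal alkene would need a seven-membered ring and is slower), the free tertiary alcohol is tolerated, and C2 carries no hydrogen and is not touched, so it stays (R).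

**Step 7**
Reactants: 13 methyl 2,4-dihydroxybenzoate
Product: 14 methyl 2,4-bis(SEM-oxy)benzoate
Conditions: SEMCl, Cs2CO3, DMF, 0 °C→rt
Reagents that add atoms: 2-(trimethylsilyl)ethoxymethyl chloride (SEMCl), C[Si](C)(C)CCOCCl
Why: Double Williamson-type O-alkylation; the caesium phenoxide in DMF is reactive enough to alkylate also the hydrogen-bonded 2-OH, giving an ester with no acidic hydrogen for the Grignard step.

**Step 8**
Reactants: 14 methyl 2,4-bis(SEM-oxy)benzoate
Product: 15 1-[2,4-bis(SEM-oxy)phenyl]cyclopropan-1-ol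
Conditions: EtMgBr, Ti(OiPr)4 (30 mol%), THF, 0 °C→rt; H2O
Reagents that add atoms: ethylmagnesium bromide, CC[Mg]Br
Why: Kulinkovich cyclopropanation: the ester is converted by the 1,2-dicarbanion equivalent formed from EtMgBr and catalytic Ti(OiPr)4 into the 1-arylcyclopropanol, a stored form of the ketone homoenolate; SEM acetals are inert to Grignard reagents.

**Step 9**
Reactants: 12 (3E)-5-[(2R)-5-bromo-2-methyl-8-(SEM-oxy)-2H-chromen-2-yl]-2-methylpent-3-en-2-ol; 15 1-[2,4-bis(SEM-oxy)phenyl]cyclopropan-1-ol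
Product: 17 1-[2,4-bis(SEM-oxy)phenyl]-3-{(2R)-2-[(2E)-4-hydroxy-4-methylpent-2-en-1-yl]-2-methyl-8-(SEM-oxy)-2H-chromen-5-yl}propan-1-one, via palladium homoenolate 16 (not isolated)
Conditions: Pd(OAc)2 (5 mol%), XPhos (10 mol%), Cs2CO3, toluene, 70 °C, dark
Reagents that add atoms: none
Why: Palladium-catalysed ring-opening cross-coupling of a cyclopropanol with an aryl bromide (homoenolate arylation): zerovalent palladium inserts into the C–Br bond of 12, the cyclopropoxide of 15 replaces bromide and strain-driven β-carbon elimination gives the palladium homoenolate 16, whose β-carbon (the carbon that is electrophilic in an enone) is joined to the electrophilic aryl carbon by reductive elimination, which the bulky biaryl phosphine makes faster than β-hydride elimination; no stereocentre is formed and 70 °C in the dark is below the temperature at which the 2H-chromene opens.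

**Step 10**
Reactants: 17 1-[2,4-bis(SEM-oxy)phenyl]-3-{(2R)-2-[(2E)-4-hydroxy-4-methylpent-2-en-1-yl]-2-methyl-8-(SEM-oxy)-2H-chromen-5-yl}propan-1-one
Product: 18 1-(2,4-dihydroxyphenyl)-3-{(2R)-8-hydroxy-2-[(2E)-4-hydroxy-4-methylpent-2-en-1-yl]-2-methyl-2H-chromen-5-yl}propan-1-one (CNP0311864.1)
Conditions: n-Bu4NF, THF/DMPU, 50 °C, Ar, dark; AcOH
Reagents that add atoms: none
Why: Fluoride-induced fragmentation of the three SEM acetals (loss of Me3SiF, ethylene and formaldehyde) frees the phenols without any acid, so the ionisable tertiary allylic alcohol and the chromene survive, and 50 °C in the dark does not open the pyran ring, so C2 stays (R).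

## Compound list

1 | 4-bromo-2-fluorophenol | Oc1ccc(Br)cc1F | starting material
2 | 4-bromo-2-fluoro-1-(SEM-oxy)benzene | C[Si](C)(C)CCOCOc1ccc(Br)cc1F | intermediate
3 | [6-bromo-2-fluoro-3-(SEM-oxy)phenyl]lithium | C[Si](C)(C)CCOCOc1ccc(Br)c([Li])c1F | intermediate (not isolated)
4 | 6-bromo-2-fluoro-3-(SEM-oxy)benzaldehyde | C[Si](C)(C)CCOCOc1ccc(Br)c(C=O)c1F | intermediate
5 | (R)-(−)-linalool, (3R)-3,7-dimethylocta-1,6-dien-3-ol | C=C[C@](C)(O)CCC=C(C)C | starting material
6 | potassium (3R)-3,7-dimethylocta-1,6-dien-3-olate (potassium linaloolate) | C=C[C@](C)([O-])CCC=C(C)C.[K+] | intermediate (not isolated)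
7 | 6-bromo-2-{[(3R)-3,7-dimethylocta-1,6-dien-3-yl]oxy}-3-(SEM-oxy)benzaldehyde | C=C[C@](C)(Oc1c(C=O)c(Br)ccc1OCOCC[Si](C)(C)C)CCC=C(C)C | intermediate
8 | 1-bromo-3-{[(3R)-3,7-dimethylocta-1,6-dien-3-yl]oxy}-2-ethenyl-4-(SEM-oxy)benzene | C=C[C@](C)(Oc1c(C=C)c(Br)ccc1OCOCC[Si](C)(C)C)CCC=C(C)C | intermediate
9 | (6R)-6-[3-bromo-2-ethenyl-6-(SEM-oxy)phenoxy]-2,6-dimethyl-3-(phenylselanyl)oct-7-en-2-ol (both C3 epimers) | C=C[C@](C)(Oc1c(C=C)c(Br)ccc1OCOCC[Si](C)(C)C)CCC([Se]c1ccccc1)C(C)(C)O | intermediate (not isolated)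
10 | (6R)-6-[3-bromo-2-ethenyl-6-(SEM-oxy)phenoxy]-2,6-dimethyl-3-(phenylseleninyl)oct-7-en-2-ol (selenoxide of 9) | C=C[C@](C)(Oc1c(C=C)c(Br)ccc1OCOCC[Si](C)(C)C)CCC([Se](=O)c1ccccc1)C(C)(C)O | intermediate (not isolated)
11 | (3E,6R)-6-[3-bromo-2-ethenyl-6-(SEM-oxy)phenoxy]-2,6-dimethylocta-3,7-dien-2-ol | C=C[C@](C)(Oc1c(C=C)c(Br)ccc1OCOCC[Si](C)(C)C)C/C=C/C(C)(C)O | intermediate
12 | (3E)-5-[(2R)-5-bromo-2-methyl-8-(SEM-oxy)-2H-chromen-2-yl]-2-methylpent-3-en-2-ol | CC(C)(O)/C=C/C[C@]1(C)C=Cc2c(Br)ccc(OCOCC[Si](C)(C)C)c2O1 | intermediate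
13 | methyl 2,4-dihydroxybenzoate | COC(=O)c1ccc(O)cc1O | starting material
14 | methyl 2,4-bis(SEM-oxy)benzoate | COC(=O)c1ccc(OCOCC[Si](C)(C)C)cc1OCOCC[Si](C)(C)C | intermediate
15 | 1-[2,4-bis(SEM-oxy)phenyl]cyclopropan-1-ol | OC1(CC1)c1ccc(OCOCC[Si](C)(C)C)cc1OCOCC[Si](C)(C)C | intermediate
16 | divalent palladium homoenolate: {3-[2,4-bis(SEM-oxy)phenyl]-3-oxopropyl}(chromen-5-yl)palladium, chromenyl group as in 12 (XPhos on Pd not drawn) | CC(C)(O)/C=C/C[C@]1(C)C=Cc2c([Pd]CCC(=O)c3ccc(OCOCC[Si](C)(C)C)cc3OCOCC[Si](C)(C)C)ccc(OCOCC[Si](C)(C)C)c2O1 | intermediate (not isolated)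
17 | 1-[2,4-bis(SEM-oxy)phenyl]-3-{(2R)-2-[(2E)-4-hydroxy-4-methylpent-2-en-1-yl]-2-methyl-8-(SEM-oxy)-2H-chromen-5-yl}propan-1-one | CC(C)(O)/C=C/C[C@]1(C)C=Cc2c(CCC(=O)c3ccc(OCOCC[Si](C)(C)C)cc3OCOCC[Si](C)(C)C)ccc(OCOCC[Si](C)(C)C)c2O1 | intermediate
18 | 1-(2,4-dihydroxyphenyl)-3-{(2R)-8-hydroxy-2-[(2E)-4-hydroxy-4-methylpent-2-en-1-yl]-2-methyl-2H-chromen-5-yl}propan-1-one | CC(C)(O)/C=C/C[C@]1(C)C=Cc2c(CCC(=O)c3ccc(O)cc3O)ccc(O)c2O1 | target

## Step count and risks

Total steps: 10. Longest linear sequence: 8 (steps 1–6, 9, 10); steps 7–8 make the second fragment.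

**Step 3 (SNAr).** A hindered tertiary alkoxide must attack a carbon flanked by CHO and OSEM, and it can instead add to the aldehyde or displace the bromide. Fallback, setting out from 4 and coming back at 7: iodine and aqueous ammonia (THF, rt) convert the aldehyde into 6-bromo-2-fluoro-3-(SEM-oxy)benzonitrile F1. The nitrile is slimmer, more activating and not electrophilic towards the alkoxide, so potassium linaloolate 6 displaces fluoride to give 6-bromo-2-{[(3R)-3,7-dimethylocta-1,6-dien-3-yl]oxy}-3-(SEM-oxy)benzonitrile F2. Reduction with i-Bu2AlH (toluene, −78 °C; aqueous KNaC4H4O6 work-up) returns aldehyde 7.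

**Step 9 (homoenolate coupling).** The palladium homoenolate 16 may lose a β-hydride (aryl vinyl ketone plus debrominated chromene), or 15 may isomerise to the ethyl ketone under carbonate at 70 °C. Fallback, setting out from 15 and coming back at 17: the homoenolate is pre-formed stoichiometrically instead of on palladium. Et2Zn (THF, 0 °C→rt) deprotonates 15 and the ring opens to ethyl{3-[2,4-bis(SEM-oxy)phenyl]-3-oxopropyl}zinc F3. This is cross-coupled with 12 in a Negishi reaction (Pd(OAc)2, SPhos, THF, 40 °C; excess F3 to allow for the free tertiary OH) to give 17, at lower temperature and without carbonate base.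

**Step 10 (global SEM removal).** Three aryl SEM acetals need warm fluoride; the chromene could partly racemise or degrade, and the formaldehyde released can attack the phenoxides. Fallback, setting out from 11 and coming back at 18: the ring closure is moved to the end. Diene 11 is coupled with 15 under the conditions of step 9 to give 1-[2,4-bis(SEM-oxy)phenyl]-3-[2-ethenyl-3-{[(3R,5E)-7-hydroxy-3,7-dimethylocta-1,5-dien-3-yl]oxy}-4-(SEM-oxy)phenyl]propan-1-one F4. The SEM groups are then removed with n-Bu4NF (DMPU, 80 °C), which is safe because no chromene is present yet, giving 1-(2,4-dihydroxyphenyl)-3-[2-ethenyl-4-hydroxy-3-{[(3R,5E)-7-hydroxy-3,7-dimethylocta-1,5-dien-3-yl]oxy}phenyl]propan-1-one F5. Ring-closing metathesis of the free triphenol (second-generation Hoveyda–Grubbs catalyst RuCl2(=CH-C6H4-2-OiPr)(SIMes), EtOAc, 40 °C, dark) then gives 18 directly.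

## Further compounds

F1 | step 3 | 6-bromo-2-fluoro-3-(SEM-oxy)benzonitrile | N#Cc1c(F)c(OCOCC[Si](C)(C)C)ccc1Br
F2 | step 3 | 6-bromo-2-{[(3R)-3,7-dimethylocta-1,6-dien-3-yl]oxy}-3-(SEM-oxy)benzonitrile | C=C[C@](C)(Oc1c(C#N)c(Br)ccc1OCOCC[Si](C)(C)C)CCC=C(C)C
F3 | step 9 | ethyl{3-[2,4-bis(SEM-oxy)phenyl]-3-oxopropyl}zinc | CC[Zn]CCC(=O)c1ccc(OCOCC[Si](C)(C)C)cc1OCOCC[Si](C)(C)C
F4 | step 10 | 1-[2,4-bis(SEM-oxy)phenyl]-3-[2-ethenyl-3-{[(3R,5E)-7-hydroxy-3,7-dimethylocta-1,5-dien-3-yl]oxy}-4-(SEM-oxy)phenyl]propan-1-one | C=C[C@](C)(Oc1c(C=C)c(CCC(=O)c2ccc(OCOCC[Si](C)(C)C)cc2OCOCC[Si](C)(C)C)ccc1OCOCC[Si](C)(C)C)C/C=C/C(C)(C)O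
F5 | step 10 | 1-(2,4-dihydroxyphenyl)-3-[2-ethenyl-4-hydroxy-3-{[(3R,5E)-7-hydroxy-3,7-dimethylocta-1,5-dien-3-yl]oxy}phenyl]propan-1-one | C=C[C@](C)(Oc1c(C=C)c(CCC(=O)c2ccc(O)cc2O)ccc1O)C/C=C/C(C)(C)O
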